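Ask which way of running this flask leaves the most target at the end.

| flask | starting material | partner | second substrate | catalyst | time | remark |
|---|---|---|---|---|---|---|
| noon | 0.33 M | 0.264 M | 0.165 M (fed, over 20.0 h) | 0.66 mM | 40 h | a stirred flask in which second substrate is dosed at a steady rate over 20.0 h without added volume, worked up at 40 h |
| summer | 0.33 M | 0.264 M (fed, over 20.0 h) | 0.165 M | 0.66 mM | 40 h | a stirred flask in which partner is dosed at a steady rate over 20.0 h without added volume, worked up at 40 h |
| dawn | 0.33 M | 0.264 M | 0.165 M | 0.66 mM | 40 h | a closed flask charged with all of it at once and left for 40 h |
| midnight | 0.33 M | 0.264 M | 0.165 M | 0.66 mM |  | a single well-mixed tank run continuously and read at steady state, 40 h in it on average |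

    starting material + partner + catalyst → catalyst + target (k1 = 0.15 L² mol⁻² s⁻¹)
    second substrate + partner + catalyst → catalyst + second product (k2 = 0.10 L² mol⁻² s⁻¹)
    starting material + partner → uncatalysed product (k3 = 1.1 × 10⁻⁶ L mol⁻¹ s⁻¹)
    starting material + target → side product (k4 = 7.9 × 10⁻⁵ L mol⁻¹ s⁻¹)

1. the set-up with the highest amount of target at the outlet or at the end, in percent of the starting material put in ("none" if the first two lie within 2 percentage points) (noon / summer / dawn / midnight / none)
2. amount of target at the outlet or at the end, in percent of the starting material put in, noon
3. amount of target at the outlet or at the end, in percent of the starting material put in, summer
4. amount of target at the outlet or at the end, in percent of the starting material put in, dawn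
5. amount of target at the outlet or at the end, in percent of the starting material put in, midnight

- a species is counted by the starting material in it: one side product counts as two
- the stated concentrations are those of everything mixed, before any reaction; amounts are the same in each set-up
- the feed brings no volume worth counting
- run time (noon): 40 h

Set the making step, starting material + partner + catalyst, beside the eating step, starting material + target. Both carry c(starting material), so it cancels from their ratio. Divide the making constant times c(catalyst) by the eating constant to get 1.25, and call this the balance ratio, the selectivity factor of the pair: the c(target) per c(partner) at which target is made as fast as it is eaten.

Drop the uncatalysed step, since its half-life of 28 d is far longer than the run. But the second substrate takes partner and gives no target, so define the share as the part of the partner's loss that goes to target. Replace the curves by fixed means: the charges for dawn, which gives 0.750, and half the second substrate's charge for noon, while its feed runs, which gives 0.857.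

Now divide the target balance by the partner balance and integrate. With a as the share over the balance ratio, the peak stands where c(target) equals the balance ratio times c(partner), and the partner left there is a, raised to one over one minus a, of its charge. So noon peaks near 0.0995 M and dawn near 0.0921 M, and noon stands higher. Divide these peaks by the starting material's charge and take them as ceilings: expect noon's end value below 30.1% and dawn's below 27.9%, since target falls after its peak. This reckoning stops at these two flasks.

The forecast gave noon as best, with 24%, 20.5%, 18.5% and 15.7% in the order asked, because “holding back the second substrate leaves more partner for early target formation”.

The simulation gives noon as best, with 26.0%, 21.2%, 20.4% and 15.7% in the same order.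

At 40.0 h noon holds 0.0858 M of target, against a balance value of 0.0272 M, so eating outruns making there. Strike the eating step from noon and the answer becomes 63.2%, which makes that step the main reason. The neighbour of noon charged with 0.083 M of starting material ends with 0.0583 M of target, below its balance value of 0.118 M, and its answer is 70.3%.

The rate constants belong to no real substance; what happens was integrated by code.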